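**Plan**
Numbering (germacrane): ring C1–C10; C9 = ketone carbon; C10 (methyl C14) and C1 = the oxirane next to it; C3, C6, C8 = angelate carbons; C4 (methyl C15) and C5 = second oxirane; C7 carries the isopropenyl group.
Cuts: C9=O back to C9–OH; C1–C10 oxirane back to the (E)-olefin; the ring bond C9–C10 (aldehyde + (E)-iodoalkene); C4–C5 oxirane back to the (Z)-olefin; (Z)-C4=C5 by silicon-tethered metathesis into western alcohol 8 (C5–C9) and eastern alcohol 14 (C1–C4, C10).
Forward: 8 (7 steps) and 14 (3 steps) are joined as a silaketal; a seven-membered dioxasilepine sets the 4Z olefin; the open chain receives the C4–C5 oxirane and the three angelates; the ten-membered ring is closed at C9–C10; the second oxirane and the ketone follow.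
Stereochemistry: C8 by Sharpless epoxidation; C7 by SN2 epoxide opening; C6 by chelation-controlled addition; C3 by chiral phosphoric acid propargylation; C4/C5 by C6–OH-directed epoxidation; C9 (temporary) by ligand-controlled ring closure, which then directs the C1/C10 epoxidation and is oxidised away.
Enabling feature: C9 and C10 are adjacent ring atoms that can both be carried as stereochemically blank sp2 carbons (aldehyde carbon; iodine-bearing carbon of the (E)-C1=C10 olefin, which encodes the trans oxirane), and the cis-fused C4–C5 oxirane bends the chain so that the two ends meet.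

Key step: step 21

Remark on the chemistry: the absolute sense of the chiral phosphoric acid (step 8) is assigned by analogy with simple aldehydes; the antipodal catalyst is taken if a first run shows the opposite sense. The enantiomer of the chiral chromium ligand (step 21) that delivers 27 is fixed in a first run.

Step 1
Reactants: 1 (E)-but-2-ene-1,4-diol
Product: 2 (E)-4-[(tert-butyldiphenylsilyl)oxy]but-2-en-1-ol
Conditions: NaH (1.0 equiv), THF, 0 °C; then t-BuPh2SiCl (1.0 equiv), rt
Reagents that add atoms: tert-butyl(chloro)diphenylsilane, CC(C)(C)[Si](Cl)(c1ccccc1)c1ccccc1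
Why: O-silylation of the sparingly soluble monosodium alkoxide of the symmetrical diol should stop at the mono-ether and so differentiates the two ends.

Step 2
Reactants: 2 (E)-4-[(tert-butyldiphenylsilyl)oxy]but-2-en-1-ol
Product: 3 [(2S,3S)-3-{[(tert-butyldiphenylsilyl)oxy]methyl}oxiran-2-yl]methanol
Conditions: Ti(OiPr)4 (10 mol %), L-(+)-diethyl tartrate (12 mol %), t-BuOOH, 4 Å molecular sieves, CH2Cl2, −20 °C
Reagents that add atoms: tert-butyl hydroperoxide, CC(C)(C)OO
Why: Sharpless asymmetric epoxidation of the (E)-allylic alcohol delivers oxygen to one olefin face under reagent control, which sets the future C8 centre and gives the trans oxirane needed for the anti C7/C8 relationship.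

Step 3
Reactants: 3 (2S,3S)-epoxy alcohol
Product: 4 (2R,3R)-4-[(tert-butyldiphenylsilyl)oxy]-2-(prop-1-en-2-yl)butane-1,3-diol
Conditions: isopropenylmagnesium bromide (3 equiv), CuI (10 mol %), THF, −40 to −10 °C
Reagents that add atoms: isopropenylmagnesium bromide, C=C(C)[Mg]Br
Why: Copper-catalysed Grignard opening of a 2,3-epoxy alcohol should occur by SN2 attack at C2, the carbon remote from the deactivating silyloxymethyl group, so that inversion there sets C7 anti to the C8 hydroxyl.

Step 4
Reactants: 4 (2R,3R)-1,3-diol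
Product: 5 (2R,4R,5R)-4-{[(tert-butyldiphenylsilyl)oxy]methyl}-2-(4-methoxyphenyl)-5-(prop-1-en-2-yl)-1,3-dioxane
Conditions: 4-MeOC6H4CH(OMe)2, pyridinium p-toluenesulfonate (cat.), CH2Cl2, rt
Reagents that add atoms: 4-methoxybenzaldehyde dimethyl acetal, COC(OC)c1ccc(OC)cc1
Why: Acid-catalysed transacetalisation of the 1,3-diol should give the thermodynamic six-membered 4-methoxybenzylidene acetal with all substituents equatorial.

Step 5
Reactants: 5 4-methoxybenzylidene acetal
Product: 6 (2R,3R)-4-[(tert-butyldiphenylsilyl)oxy]-3-[(4-methoxybenzyl)oxy]-2-(prop-1-en-2-yl)butan-1-ol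
Conditions: i-Bu2AlH (3 equiv), CH2Cl2, −78 to 0 °C
Reagents that add atoms: none
Why: Regioselective reductive acetal opening, in which aluminium binds the less hindered primary oxygen and releases it as the alcohol, should leave the 4-methoxybenzyl ether on the secondary C8 oxygen.

Step 6
Reactants: 6 primary alcohol
Product: 7 (2S,3R)-4-[(tert-butyldiphenylsilyl)oxy]-3-[(4-methoxybenzyl)oxy]-2-(prop-1-en-2-yl)butanal
Conditions: Dess–Martin periodinane, NaHCO3, CH2Cl2, 0 °C; used directly
Reagents that add atoms: none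
Why: Dess–Martin oxidation under buffered, non-basic conditions should give the α-isopropenyl aldehyde without epimerisation at C7 or migration of the double bond into conjugation.

Step 7
Reactants: 7 aldehyde
Product: 8 (3R,4R,5R)-6-[(tert-butyldiphenylsilyl)oxy]-5-[(4-methoxybenzyl)oxy]-4-(prop-1-en-2-yl)hex-1-en-3-ol
Conditions: MgBr2·OEt2 (3 equiv), CH2Cl2, −78 °C; then vinylmagnesium bromide, −78 °C
Reagents that add atoms: vinylmagnesium bromide, C=C[Mg]Br
Why: Chelation-controlled Grignard addition, in which magnesium bridges the aldehyde and the β-OPMB oxygen in a six-membered chelate with the C7 and C8 substituents equatorial, should bring vinyl in anti to the isopropenyl group and set C6 (2,3-anti).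

Step 8
Reactants: 9 methacrolein
Product: 10 (3S)-2-methylhex-1-en-5-yn-3-ol
Conditions: allenylboronic acid pinacol ester, (S)-3,3′-bis(2,4,6-triisopropylphenyl)-1,1′-binaphthyl-2,2′-diyl hydrogen phosphate (5 mol %), 4 Å molecular sieves, toluene, −20 °C
Reagents that add atoms: allenylboronic acid pinacol ester, C=C=CB1OC(C)(C)C(C)(C)O1
Why: Chiral Brønsted acid-catalysed propargylation (SE2′ addition of the allenylboronate through a six-membered chair transition state held by the phosphoric acid) should set the C3 carbinol under catalyst control.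

Step 9
Reactants: 10 (3S)-2-methylhex-1-en-5-yn-3-ol
Product: 12 (3S)-2-methylhept-1-en-5-yn-3-ol, via dilithium alkoxide-acetylide 11 (not isolated)
Conditions: n-BuLi (2.1 equiv), THF, −78 °C; then MeI (1.05 equiv), −78 °C to rt
Reagents that add atoms: iodomethane, CI
Why: In the dianion the acetylide carbon is the better nucleophile than the lithium alkoxide in THF, so C-methylation should install the C14 methyl.

Step 10
Reactants: 12 (3S)-2-methylhept-1-en-5-yn-3-ol
Product: 14 (3S,5E)-6-iodo-2-methylhepta-1,5-dien-3-ol, via alkenylzirconocene chloride 13 (not isolated)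
Conditions: Cp2Zr(H)Cl (2.5 equiv), THF, rt to 45 °C; then I2, 0 °C
Reagents that add atoms: iodine, II
Why: Hydrozirconation adds H–Zr syn across the alkyne with zirconium at the less hindered methyl-bearing carbon, and iododezirconation with retention should give the (E)-2-iodoalkene that encodes the C1=C10 geometry.

Step 11
Reactants: 8 western allylic alcohol; 14 eastern allylic alcohol
Product: 16 mixed diisopropylsilylene bis-ether of 8 and 14, via chlorosilyl ether 15 (not isolated)
Conditions: 8, i-Pr2SiCl2 (3 equiv), imidazole, CH2Cl2, 0 °C; excess silane removed in vacuo; then 14, imidazole, DMF, rt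
Reagents that add atoms: dichlorodiisopropylsilane, CC(C)[Si](Cl)(Cl)C(C)C
Why: Stepwise O-silylation with a dichlorosilane should link the two secondary allylic alcohols through a temporary silicon tether (O6–Si–O3).

Step 12
Reactants: 16 silaketal
Product: 17 2,2-diisopropyl-5-methyl-4,7-dihydro-1,3,2-dioxasilepine bearing the chain of 14 at C4 and the chain of 8 at C7
Conditions: second-generation Grubbs catalyst RuCl2(=CHPh)(PCy3)(H2IMes) (10 mol %), toluene (3 mM), 90 °C
Reagents that add atoms: none
Why: Ring-closing metathesis within the tether forms a seven-membered ring whose size enforces the (Z)-configuration of the new trisubstituted C4=C5 olefin, while the trisubstituted iodoalkene and the hindered isopropenyl group should stay out of the reaction.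

Step 13
Reactants: 17 dioxasilepine
Product: 18 (Z)-ene-1,4-diol with C3–OH and C6–OH free, O8 as 4-methoxybenzyl ether and O9 as tert-butyldiphenylsilyl ether
Conditions: HF·pyridine, pyridine, THF, 0 °C
Reagents that add atoms: none
Why: Fluoride should cleave the two Si–O bonds of the dialkoxysilane far faster than the tert-butyldiphenylsilyl ether and so release both allylic hydroxyls.

Step 14
Reactants: 18 (Z)-ene-1,4-diol
Product: 19 O6,O8-(4-methoxybenzylidene) acetal with C3–OH free
Conditions: DDQ (1.2 equiv), 4 Å molecular sieves, CH2Cl2, 0 °C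
Reagents that add atoms: none
Why: Anhydrous DDQ oxidation of the 4-methoxybenzyl ether gives an oxocarbenium ion that the syn-1,3 C6 hydroxyl should trap as the six-membered all-equatorial benzylidene acetal, which masks O6 and O8 and leaves only the C3 hydroxyl free.

Step 15
Reactants: 19 acetal alcohol
Product: 20 C3 angelate of 19
Conditions: angelic acid, 2,4,6-trichlorobenzoyl chloride, Et3N, toluene, rt; then 19, toluene, 70 °C
Reagents that add atoms: angelic acid, C/C=C(/C)C(=O)O
Why: Yamaguchi-type esterification through the preformed mixed anhydride should acylate the only free hydroxyl without the nucleophilic catalysis that isomerises an angelate to a tiglate.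

Step 16
Reactants: 20 C3 angelate acetal
Product: 21 C3 angelate with C6–OH and C8–OH free and the (4Z)-olefin
Conditions: AcOH/THF/H2O (4:1:1), 40 °C
Reagents that add atoms: none
Why: Mild aqueous acid should hydrolyse the benzylidene acetal while the ester, the silyl ether and the iodoalkene survive.

Step 17
Reactants: 21 allylic 1,3-diol
Product: 22 (4S,5R)-4,5-epoxide with C6–OH and C8–OH free
Conditions: Ti(OiPr)4 (20 mol %), t-BuOOH (1.5 equiv), 4 Å molecular sieves, CH2Cl2, −20 °C
Reagents that add atoms: tert-butyl hydroperoxide, CC(C)(C)OO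
Why: In this hydroxyl-directed epoxidation A(1,3) strain between C3 and the C6 substituents holds C6–H in the olefin plane, so the titanium-bound C6 alkoxide should deliver oxygen to its own face (threo) and set C4 and C5 of the cis oxirane, while the C3 ester cannot direct and the unbound isopropenyl olefin is not touched.

Step 18
Reactants: 22 epoxy diol
Product: 23 tris-angelate with O9 as tert-butyldiphenylsilyl ether
Conditions: angelic acid (4 equiv), 2,4,6-trichlorobenzoyl chloride, Et3N, toluene, rt; then 22, toluene, 70 °C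
Reagents that add atoms: angelic acid, C/C=C(/C)C(=O)O
Why: The same mixed-anhydride (Yamaguchi-type) esterification should acylate the C6 and C8 hydroxyls with retention of the (Z)-geometry of the acyl group.

Step 19
Reactants: 23 silyl ether
Product: 24 primary C9 alcohol
Conditions: HF·pyridine, pyridine, THF, rt
Reagents that add atoms: none
Why: Buffered HF·pyridine should remove the primary silyl ether without the basic conditions that cause acyl migration from O8, and the oxirane flanked by two acyloxy groups is deactivated toward acid opening.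

Step 20
Reactants: 24 primary alcohol
Product: 25 C9 aldehyde (seco-aldehyde with the (E)-iodoalkene at C1=C10)
Conditions: Dess–Martin periodinane, NaHCO3, CH2Cl2, 0 °C; used at once
Reagents that add atoms: none
Why: Dess–Martin oxidation under neutral conditions should give the α-acyloxy aldehyde without epimerisation at C8.

Step 21
Reactants: 25 iodoalkene aldehyde
Product: 27 (9R)-ten-membered allylic carbinol, via alkenylchromium dichloride 26 (not isolated)
Conditions: CrCl2 (8 equiv), NiCl2 (10 mol %), the appropriate enantiomer of N-[2-(4-isopropyl-4,5-dihydro-1,3-oxazol-2-yl)-6-methylphenyl]methanesulfonamide (8.8 equiv), Et3N (8.8 equiv), THF, rt; 25 added over 12 h (final 2 mM)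
Reagents that add atoms: none
Why: Zerovalent nickel formed in situ inserts into the C10–I bond and hands the alkenyl group to chromium with retention of the (E)-geometry, and the alkenylchromium 26, inert toward the three angelates and the oxirane, adds to the C9 aldehyde. The closest known reaction type is the Nozaki–Hiyama–Kishi macrocyclisation of iodoalkene aldehydes, which has closed nine- and ten-membered carbocycles containing (E)-trisubstituted olefins. The ten-membered ring closes by exo addition to the C9 carbonyl (10-exo-trig), with the cis-fused C4–C5 oxirane and the all-syn C6–C8 substituents acting as turn elements and high dilution suppressing oligomers. The new C9 stereocentre is set by the chiral sulfonamide ligand on chromium (reagent control), which has to override the intrinsic non-chelated bias of the α-acyloxy aldehyde; the 9R carbinol is wanted because it later delivers the epoxidising metal to the required face of C1=C10. The step needs chemoselectivity for the aldehyde over the esters and retention of olefin geometry, both intrinsic to alkenylchromium reagents, and the non-basic medium leaves C8 untouched.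

Step 22
Reactants: 27 (9R)-allylic carbinol
Product: 28 1,10:4,5-diepoxy carbinol
Conditions: VO(acac)2 (10 mol %), t-BuOOH (1.5 equiv), CH2Cl2, 0 °C
Reagents that add atoms: tert-butyl hydroperoxide, CC(C)(C)OO
Why: In this vanadium-catalysed hydroxyl-directed epoxidation the C9 vanadate ester should deliver oxygen to C1=C10 from the face it occupies in the conformer that minimises A(1,2) strain with the C14 methyl (erythro), which sets C1 and C10, and the (E)-olefin gives the trans oxirane.

Step 23
Reactants: 28 epoxy carbinol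
Product: 29 target, (1S,3S,4S,5R,6S,7R,8R,10R)-1,10:4,5-diepoxy-9-oxogermacr-11-ene-3,6,8-triyl tris[(Z)-2-methylbut-2-enoate]
Conditions: Dess–Martin periodinane, NaHCO3, CH2Cl2, 0 °C to rt
Reagents that add atoms: none
Why: Dess–Martin oxidation of the epoxy alcohol to the α,β-epoxy ketone under neutral conditions should erase the temporary C9 stereocentre without epimerising C8.

**Compound list**
1 | (E)-but-2-ene-1,4-diol | OC/C=C/CO | starting material
2 | (E)-4-[(tert-butyldiphenylsilyl)oxy]but-2-en-1-ol | OC/C=C/CO[Si](c1ccccc1)(c1ccccc1)C(C)(C)C | intermediate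
3 | [(2S,3S)-3-{[(tert-butyldiphenylsilyl)oxy]methyl}oxiran-2-yl]methanol | OC[C@@H]1O[C@H]1CO[Si](c1ccccc1)(c1ccccc1)C(C)(C)C | intermediate
4 | (2R,3R)-4-[(tert-butyldiphenylsilyl)oxy]-2-(prop-1-en-2-yl)butane-1,3-diol | OC[C@@H](C(C)=C)[C@@H](O)CO[Si](c1ccccc1)(c1ccccc1)C(C)(C)C | intermediate
5 | (2R,4R,5R)-4-{[(tert-butyldiphenylsilyl)oxy]methyl}-2-(4-methoxyphenyl)-5-(prop-1-en-2-yl)-1,3-dioxane (all substituents equatorial) | COc1ccc(cc1)[C@@H]1OC[C@@H](C(C)=C)[C@H](CO[Si](c2ccccc2)(c2ccccc2)C(C)(C)C)O1 | intermediate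
6 | (2R,3R)-4-[(tert-butyldiphenylsilyl)oxy]-3-[(4-methoxybenzyl)oxy]-2-(prop-1-en-2-yl)butan-1-ol | OC[C@@H](C(C)=C)[C@@H](OCc1ccc(OC)cc1)CO[Si](c1ccccc1)(c1ccccc1)C(C)(C)C | intermediate
7 | (2S,3R)-4-[(tert-butyldiphenylsilyl)oxy]-3-[(4-methoxybenzyl)oxy]-2-(prop-1-en-2-yl)butanal | O=C[C@@H](C(C)=C)[C@@H](OCc1ccc(OC)cc1)CO[Si](c1ccccc1)(c1ccccc1)C(C)(C)C | intermediate
8 | (3R,4R,5R)-6-[(tert-butyldiphenylsilyl)oxy]-5-[(4-methoxybenzyl)oxy]-4-(prop-1-en-2-yl)hex-1-en-3-ol (western fragment; carbinol = C6, then C7, C8, C9) | C=C[C@@H](O)[C@@H](C(C)=C)[C@@H](OCc1ccc(OC)cc1)CO[Si](c1ccccc1)(c1ccccc1)C(C)(C)C | intermediate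
9 | methacrolein (2-methylprop-2-enal) | CC(=C)C=O | starting material
10 | (3S)-2-methylhex-1-en-5-yn-3-ol | C=C(C)[C@@H](O)CC#C | intermediate
11 | dilithium alkoxide-acetylide of 10 | C=C(C)[C@@H]([O-])CC#[C-].[Li+].[Li+] | intermediate (not isolated)
12 | (3S)-2-methylhept-1-en-5-yn-3-ol | C=C(C)[C@@H](O)CC#CC | intermediate
13 | (E)-alkenylzirconocene chloride from 12 (zirconium on the methyl-bearing carbon, hydroxyl as zirconocene alkoxide) | C=C(C)[C@@H](O[Zr](Cl)(C1C=CC=C1)C1C=CC=C1)C/C=C(/[Zr](Cl)(C1C=CC=C1)C1C=CC=C1)C | intermediate (not isolated)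
14 | (3S,5E)-6-iodo-2-methylhepta-1,5-dien-3-ol (eastern fragment; carbinol = C3) | C=C(C)[C@@H](O)C/C=C(/I)C | intermediate
15 | chloro(diisopropyl)silyl ether of 8 | C=C[C@@H](O[Si](Cl)(C(C)C)C(C)C)[C@@H](C(C)=C)[C@@H](OCc1ccc(OC)cc1)CO[Si](c1ccccc1)(c1ccccc1)C(C)(C)C | intermediate (not isolated)
16 | mixed diisopropylsilylene bis-ether joining O6 of 8 and O3 of 14 | C=C[C@@H](O[Si](C(C)C)(C(C)C)O[C@H](C(C)=C)C/C=C(/I)C)[C@@H](C(C)=C)[C@@H](OCc1ccc(OC)cc1)CO[Si](c1ccccc1)(c1ccccc1)C(C)(C)C | intermediate
17 | 2,2-diisopropyl-5-methyl-4,7-dihydro-1,3,2-dioxasilepine; ring C4 (= target C3, S as in 14) bears the (E)-3-iodobut-2-enyl group, ring C7 (= target C6) the C7–C9 chain of 8; ring olefin Z | CC1=C[C@H]([C@@H](C(C)=C)[C@@H](OCc2ccc(OC)cc2)CO[Si](c2ccccc2)(c2ccccc2)C(C)(C)C)O[Si](C(C)C)(C(C)C)O[C@H]1C/C=C(/I)C | intermediate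
18 | open-chain (1E,4Z)-diene 3,6-diol: O8 4-methoxybenzyl ether, O9 tert-butyldiphenylsilyl ether, iodine on C10 (configurations as in 8 and 14) | CC(C)(C)[Si](c1ccccc1)(c1ccccc1)OC[C@H](OCc1ccc(OC)cc1)[C@H](C(C)=C)[C@H](O)/C=C(/C)[C@@H](O)C/C=C(/I)C | intermediate
19 | O6,O8-(4-methoxybenzylidene) acetal of the chain (all-equatorial 1,3-dioxane), C3–OH free | CC(C)(C)[Si](c1ccccc1)(c1ccccc1)OC[C@@H]1O[C@H](c2ccc(OC)cc2)O[C@H](/C=C(/C)[C@@H](O)C/C=C(/I)C)[C@H]1C(C)=C | intermediate
20 | C3 (Z)-2-methylbut-2-enoate of 19 | CC(C)(C)[Si](c1ccccc1)(c1ccccc1)OC[C@@H]1O[C@H](c2ccc(OC)cc2)O[C@H](/C=C(/C)[C@@H](OC(=O)/C(C)=C\C)C/C=C(/I)C)[C@H]1C(C)=C | intermediate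
21 | C3 angelate with free C6 and C8 hydroxyls, (4Z)-olefin, O9 silyl ether | CC(C)(C)[Si](c1ccccc1)(c1ccccc1)OC[C@H](O)[C@H](C(C)=C)[C@H](O)/C=C(/C)[C@@H](OC(=O)/C(C)=C\C)C/C=C(/I)C | intermediate
22 | (4S,5R)-4,5-epoxide of 21 (cis oxirane, threo to the C6 hydroxyl) | CC(C)(C)[Si](c1ccccc1)(c1ccccc1)OC[C@H](O)[C@H](C(C)=C)[C@H](O)[C@H]1O[C@@]1(C)[C@@H](OC(=O)/C(C)=C\C)C/C=C(/I)C | intermediate
23 | 3,6,8-tris-angelate of the 4,5-epoxy chain, O9 silyl ether | CC(C)(C)[Si](c1ccccc1)(c1ccccc1)OC[C@H](OC(=O)/C(C)=C\C)[C@H](C(C)=C)[C@H](OC(=O)/C(C)=C\C)[C@H]1O[C@@]1(C)[C@@H](OC(=O)/C(C)=C\C)C/C=C(/I)C | intermediate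
24 | primary C9 alcohol of the tris-angelate | OC[C@H](OC(=O)/C(C)=C\C)[C@H](C(C)=C)[C@H](OC(=O)/C(C)=C\C)[C@H]1O[C@@]1(C)[C@@H](OC(=O)/C(C)=C\C)C/C=C(/I)C | intermediate
25 | C9 aldehyde (9,10-seco compound: aldehyde at C9, (E)-iodoalkene at C1=C10) | O=C[C@H](OC(=O)/C(C)=C\C)[C@H](C(C)=C)[C@H](OC(=O)/C(C)=C\C)[C@H]1O[C@@]1(C)[C@@H](OC(=O)/C(C)=C\C)C/C=C(/I)C | intermediate
26 | alkenylchromium dichloride from 25 (chromium on C10) | O=C[C@H](OC(=O)/C(C)=C\C)[C@H](C(C)=C)[C@H](OC(=O)/C(C)=C\C)[C@H]1O[C@@]1(C)[C@@H](OC(=O)/C(C)=C\C)C/C=C(/[Cr](Cl)Cl)C | intermediate (not isolated)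
27 | (9R)-ten-membered allylic carbinol: (1(10)E)-olefin, 4,5-oxirane, three angelates | C=C(C)[C@@H]1[C@H](OC(=O)/C(C)=C\C)[C@H]2O[C@@]2(C)[C@@H](OC(=O)/C(C)=C\C)C/C=C(\C)[C@@H](O)[C@@H]1OC(=O)/C(C)=C\C | intermediate
28 | 1,10:4,5-diepoxy C9 carbinol (same spatial arrangement at C9 as in 27; 9S by the sequence rule) | C=C(C)[C@@H]1[C@H](OC(=O)/C(C)=C\C)[C@H]2O[C@@]2(C)[C@@H](OC(=O)/C(C)=C\C)C[C@@H]2O[C@@]2(C)[C@@H](O)[C@@H]1OC(=O)/C(C)=C\C | intermediate
29 | (1S,3S,4S,5R,6S,7R,8R,10R)-1,10:4,5-diepoxy-9-oxogermacr-11-ene-3,6,8-triyl tris[(Z)-2-methylbut-2-enoate] | C=C(C)[C@@H]1[C@H](OC(=O)/C(C)=C\C)[C@H]2O[C@@]2(C)[C@@H](OC(=O)/C(C)=C\C)C[C@@H]2O[C@@]2(C)C(=O)[C@@H]1OC(=O)/C(C)=C\C | target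

**Count and risks**
Total step count: 23. Longest linear sequence: 20 steps (steps 1–7 and 11–23, from 1 to 29).

Steps most likely to fail:

Step 21. Intermolecular coupling may compete with the slow ten-membered closure under the ligand-loaded chromium reagent, and facial selectivity in the addition to the C9 aldehyde may be poor if the ligand and the α-acyloxy stereocentre are mismatched. The fallback sets out from 25 and comes back at 27. The ring is closed with ligand-free CrCl2/NiCl2 in DMSO at high dilution, and the carbinol is accepted as a mixture of 27 and its C9 epimer, the (9S)-carbinol F1. The mixture is oxidised with Dess–Martin periodinane to the single (1(10)E)-cyclodecadienone F2. C9 is then set by Corey–Bakshi–Shibata reduction ((S)- or (R)-1-methyl-3,3-diphenyltetrahydro-1H,3H-pyrrolo[1,2-c][1,3,2]oxazaborole, catecholborane, toluene, −78 °C), keeping the catalyst antipode that leads to 27.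

Step 22. Facial selectivity may be poor if attack from the exposed ring face outruns hydroxyl delivery, and the acyl group may migrate from O8 to the metal-bound O9. The fallback sets out from 27 and comes back at 28. The carbinol is masked as its triethylsilyl ether F3 (Et3SiOSO2CF3, 2,6-lutidine, CH2Cl2, −78 °C). The (E)-trisubstituted olefin is then epoxidised under reagent control by Shi epoxidation (fructose-derived ketone or its enantiomer, Oxone, K2CO3, MeCN/dimethoxymethane/water, 0 °C) to the epoxy silyl ether F4. HF·pyridine frees the alcohol.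

Step 18. Acylation of the two hindered hydroxyls may be slow, with isomerisation of the acyl donor to the (E)-isomer (tiglate) or base-induced migration of the oxirane competing. The fallback sets out from 22 and comes back at 23. Both hydroxyls are esterified with the saturated 2-[bis(2,2,2-trifluoroethoxy)phosphoryl]propanoic acid (N,N′-diisopropylcarbodiimide, catalytic 4-(dimethylamino)pyridine, CH2Cl2) to the bis-phosphonate F5. Both (Z)-2-methylbut-2-enoates are then built on the substrate by Still–Gennari olefination with acetaldehyde (KN(SiMe3)2, 18-crown-6, THF, −78 °C).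

Further compounds
F1 | step 21 | (9S)-carbinol, C9 epimer of 27 | C=C(C)[C@@H]1[C@H](OC(=O)/C(C)=C\C)[C@H]2O[C@@]2(C)[C@@H](OC(=O)/C(C)=C\C)C/C=C(\C)[C@H](O)[C@@H]1OC(=O)/C(C)=C\C
F2 | step 21 | (1(10)E)-4,5-epoxy-9-oxo cyclodecadienone tris-angelate | C=C(C)[C@@H]1[C@H](OC(=O)/C(C)=C\C)[C@H]2O[C@@]2(C)[C@@H](OC(=O)/C(C)=C\C)C/C=C(\C)C(=O)[C@@H]1OC(=O)/C(C)=C\C
F3 | step 22 | C9 triethylsilyl ether of 27 | C=C(C)[C@@H]1[C@H](OC(=O)/C(C)=C\C)[C@H]2O[C@@]2(C)[C@@H](OC(=O)/C(C)=C\C)C/C=C(\C)[C@@H](O[Si](CC)(CC)CC)[C@@H]1OC(=O)/C(C)=C\C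
F4 | step 22 | C9 triethylsilyl ether of 28 | C=C(C)[C@@H]1[C@H](OC(=O)/C(C)=C\C)[C@H]2O[C@@]2(C)[C@@H](OC(=O)/C(C)=C\C)C[C@@H]2O[C@@]2(C)[C@@H](O[Si](CC)(CC)CC)[C@@H]1OC(=O)/C(C)=C\C
F5 | step 18 | 6,8-bis{2-[bis(2,2,2-trifluoroethoxy)phosphoryl]propanoate} of 22 | CC(C)(C)[Si](c1ccccc1)(c1ccccc1)OC[C@H](OC(=O)C(C)P(=O)(OCC(F)(F)F)OCC(F)(F)F)[C@H](C(C)=C)[C@H](OC(=O)C(C)P(=O)(OCC(F)(F)F)OCC(F)(F)F)[C@H]1O[C@@]1(C)[C@@H](OC(=O)/C(C)=C\C)C/C=C(/I)C
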